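**Plan**

Ring numbering used below: C1 = C(OH)(C7H2OBz), C2 = CH(OAc), C3 = CH(OBz), C4=C5 the alkene, C6 = CH(OH).
- Cuts: the O7 benzoate and an O6 methoxymethyl ether come off first. The ring is then cut in one retro-step at C4=C5 and at C6–C1. This separates a two-carbon unit (C5, C6, from a Z-γ-alkoxyallylboronate) from the open-chain hex-5-en-2-ulose C7–C1(=O)–C2–C3–C4H=CH2, which comes from a 6-iodo-D-fructofuranoside by ring fragmentation.
- Forward order: the furanose and dioxane rings of the fructoside are temporary and are opened in steps 4 and 6. The only carbocycle arises in step 9, where a five-membered dioxaborolane closes first and the cyclohexene second.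
- Enabling feature: C1 is a ketone carbon flanked by the C7 hydroxymethyl group, and C4 is a vinyl carbon. The C7 hydroxyl captures boron and delivers C6 to C1, after which C4 and C5 are terminal alkene carbons placed for a six-membered ring closure.
- Stereochemistry: C2 and C3 are C3 and C4 of D-fructose. C6 follows from the Z geometry of the reagent in the chair-like allyl transfer, and C1 from Felkin–Anh control by C2.

Key step: step 9

Remark: compounds 5–7 may form as anomeric mixtures in step 4; the α-anomers are drawn, and the anomeric centre disappears in step 6.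

**Route**

Step 1
Reactants: 1 D-fructose
Product: 2 methyl 1,3-O-isopropylidene-α-D-fructofuranoside
Conditions: Me2C(OMe)2, SnCl2 (cat.), 1,2-dimethoxyethane, reflux
Reagents that add atoms: 2,2-dimethoxypropane COC(C)(C)OC
Why: Acid-catalysed Fischer glycosidation combined with transacetalisation should trap the furanose form as the methyl α-glycoside whose cis-disposed O1 and O3 are bridged by the six-membered isopropylidene acetal, leaving O4 and O6 free; only the anomeric centre is new and it is lost later.

Step 2
Reactants: 2 methyl 1,3-O-isopropylidene-α-D-fructofuranoside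
Product: 3 methyl 6-deoxy-6-iodo-1,3-O-isopropylidene-α-D-fructofuranoside
Conditions: PPh3, I2, imidazole, THF, 0 °C → rt
Reagents that add atoms: iodine II
Why: Appel-type iodination (Garegg–Samuelsson conditions) should convert only the primary 6-hydroxyl, because SN2 displacement of the oxyphosphonium ion is much slower at the secondary 4-position.

Step 3
Reactants: 3 methyl 6-deoxy-6-iodo-1,3-O-isopropylidene-α-D-fructofuranoside
Product: 4 methyl 4-O-benzoyl-6-deoxy-6-iodo-1,3-O-isopropylidene-α-D-fructofuranoside
Conditions: BzCl, pyridine, DMAP (cat.), CH2Cl2, 0 °C → rt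
Reagents that add atoms: benzoyl chloride O=C(Cl)c1ccccc1
Why: DMAP-catalysed esterification of the only free hydroxyl installs the benzoate that becomes the C3 benzoate of the target.

Step 4
Reactants: 4 methyl 4-O-benzoyl-6-deoxy-6-iodo-1,3-O-isopropylidene-α-D-fructofuranoside
Product: 5 methyl 4-O-benzoyl-6-deoxy-6-iodo-α-D-fructofuranoside
Conditions: TsOH·H2O (cat.), MeOH, rt
Reagents that add atoms: none
Why: Acid-catalysed transacetalisation in methanol should remove the isopropylidene group while the solvent keeps the ketofuranoside as its methyl glycoside, and the trans relation of O3 and O4 on the furanose disfavours benzoyl migration.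

Step 5
Reactants: 5 methyl 4-O-benzoyl-6-deoxy-6-iodo-α-D-fructofuranoside
Product: 7 methyl 3-O-acetyl-4-O-benzoyl-6-deoxy-6-iodo-1-O-triethylsilyl-α-D-fructofuranoside, via silyl ether 6 (not isolated)
Conditions: Et3SiCl (1.05 equiv), pyridine, CH2Cl2, −40 °C; then Ac2O, DMAP (cat.), rt
Reagents that add atoms: chlorotriethylsilane CC[Si](Cl)(CC)CC; acetic anhydride CC(=O)OC(C)=O
Why: Regioselective silyl ether formation at the primary 1-hydroxyl is much faster than at the hindered secondary 3-hydroxyl, so the acetic anhydride added to the same flask esterifies only O3, giving the acetate that becomes the C2 acetate of the target.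

Step 6
Reactants: 7 methyl 3-O-acetyl-4-O-benzoyl-6-deoxy-6-iodo-1-O-triethylsilyl-α-D-fructofuranoside
Product: 9 (3S,4R)-3-acetoxy-1-hydroxy-2-oxohex-5-en-4-yl benzoate, via silyl ether ketone 8 (not isolated)
Conditions: Zn dust, THF/H2O (4:1), ultrasound, 40 °C; then AcOH/THF/H2O (3:1:1), rt
Reagents that add atoms: none
Why: Zn insertion into the C–I bond and β-elimination of the ring oxygen (Bernet–Vasella reductive fragmentation) should open the furanoside to the terminal alkene and release the ketone by loss of methoxide, after which acid hydrolysis cleaves the primary silyl ether; the two stereocentres are not touched.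

Step 7
Reactants: 10 allyl alcohol
Product: 11 allyl methoxymethyl ether
Conditions: MeOCH2Cl, iPr2NEt, CH2Cl2, 0 °C → rt
Reagents that add atoms: chloromethyl methyl ether COCCl
Why: Williamson-type O-alkylation of the alcohol with the reactive α-chloro ether under amine base gives the acetal ether.

Step 8
Reactants: 11 allyl methoxymethyl ether
Product: 12 diisopropyl [(2Z)-3-(methoxymethoxy)prop-2-en-1-yl]boronate
Conditions: s-BuLi, THF, −78 °C; B(OiPr)3; then HCl (1.0 equiv, Et2O), −78 °C → rt
Reagents that add atoms: triisopropyl borate CC(C)OB(OC(C)C)OC(C)C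
Why: Deprotonation gives the internally chelated Z-configured oxyallyl anion, which is borylated at the carbon remote from oxygen (electrophilic trapping of an allyl anion by a borate ester), and protonolysis of the ate complex releases the Z-γ-alkoxyallylboronate.

Step 9
Reactants: 9 (3S,4R)-3-acetoxy-1-hydroxy-2-oxohex-5-en-4-yl benzoate; 12 diisopropyl [(2Z)-3-(methoxymethoxy)prop-2-en-1-yl]boronate
Product: 15 (1R,2S,3R,6S)-2-acetoxy-3-benzoyloxy-1-(hydroxymethyl)-6-(methoxymethoxy)cyclohex-4-en-1-ol, via diene borate 13 (not isolated), via spiro borate 14 (not isolated)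
Conditions: 12 (0.95 equiv), CH2Cl2, rt; then second-generation Grubbs catalyst (5 mol %), 40 °C, same flask; aqueous work-up
Reagents that add atoms: none
Why: The primary hydroxyl of 9 exchanges with an isopropoxy group of 12, so the allyl group is transferred inside a boron-bridged chair transition state (hydroxyl-directed allylboration of an α-hydroxy ketone is the closest known type); the oxygen-bearing γ-carbon bonds to the ketone carbon with allylic transposition, which makes the C6–C1 bond and a second terminal alkene, and the Grubbs catalyst added to the same flask then joins the two vinyl groups by ring-closing olefin metathesis to make C4=C5 with loss of ethene. Two rings close: the temporary five-membered dioxaborolane by O–B ligand exchange, and the cyclohexene by six-membered ring-closing metathesis, in which the cis alkene is enforced by ring size. C6 is set by the Z geometry of the enol ether, which places the methoxymethoxy group axial in the chair; because the boron-tethered CH2O arm is forced axial and the C2-bearing chain equatorial, this should give the syn (ring-trans) relation between O6 and O1. C1 is set by the acetoxy stereocentre C2 on that equatorial chain, which should direct attack to the Felkin–Anh face (anti relation of O1 and O2, cis on the ring). The step needs γ-regioselectivity, which is inherent in the cyclic allyl transfer; ketone-over-ester chemoselectivity, secured by the intramolecular delivery; and a catalyst that is not quenched by the enol ether of 12, secured by using 12 as the limiting component and adding the catalyst only after it is consumed.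

Step 10
Reactants: 15 (1R,2S,3R,6S)-2-acetoxy-3-benzoyloxy-1-(hydroxymethyl)-6-(methoxymethoxy)cyclohex-4-en-1-ol
Product: 16 [(1R,2S,3R,6S)-2-acetoxy-3-benzoyloxy-1-hydroxy-6-(methoxymethoxy)cyclohex-4-en-1-yl]methyl benzoate
Conditions: BzCl (1.1 equiv), pyridine, CH2Cl2, 0 °C
Reagents that add atoms: benzoyl chloride O=C(Cl)c1ccccc1
Why: Selective esterification should occur at the primary hydroxyl, which is acylated far faster than the tertiary one.

Step 11
Reactants: 16 [(1R,2S,3R,6S)-2-acetoxy-3-benzoyloxy-1-hydroxy-6-(methoxymethoxy)cyclohex-4-en-1-yl]methyl benzoate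
Product: 17 [(1R,2S,3R,6S)-2-acetoxy-3-benzoyloxy-1,6-dihydroxycyclohex-4-en-1-yl]methyl benzoate
Conditions: ZnBr2, n-PrSH, CH2Cl2, 0 °C
Reagents that add atoms: none
Why: Lewis-acid-assisted thiolysis of the methoxymethyl acetal (acetal exchange to the O,S-acetal of the thiol) should free the C6 hydroxyl under conditions too mild to cleave or move the three esters.

**Compound list**

1 | D-fructose (open-chain form drawn) | OCC(=O)[C@@H](O)[C@H](O)[C@H](O)CO | starting material
2 | methyl 1,3-O-isopropylidene-α-D-fructofuranoside | CO[C@@]12O[C@H](CO)[C@@H](O)[C@@H]1OC(C)(C)OC2 | intermediate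
3 | methyl 6-deoxy-6-iodo-1,3-O-isopropylidene-α-D-fructofuranoside | CO[C@@]12O[C@H](CI)[C@@H](O)[C@@H]1OC(C)(C)OC2 | intermediate
4 | methyl 4-O-benzoyl-6-deoxy-6-iodo-1,3-O-isopropylidene-α-D-fructofuranoside | CO[C@@]12O[C@H](CI)[C@@H](OC(=O)c3ccccc3)[C@@H]1OC(C)(C)OC2 | intermediate
5 | methyl 4-O-benzoyl-6-deoxy-6-iodo-α-D-fructofuranoside | CO[C@@]1(CO)O[C@H](CI)[C@@H](OC(=O)c2ccccc2)[C@@H]1O | intermediate
6 | methyl 4-O-benzoyl-6-deoxy-6-iodo-1-O-triethylsilyl-α-D-fructofuranoside | CO[C@@]1(CO[Si](CC)(CC)CC)O[C@H](CI)[C@@H](OC(=O)c2ccccc2)[C@@H]1O | intermediate (not isolated)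
7 | methyl 3-O-acetyl-4-O-benzoyl-6-deoxy-6-iodo-1-O-triethylsilyl-α-D-fructofuranoside | CO[C@@]1(CO[Si](CC)(CC)CC)O[C@H](CI)[C@@H](OC(=O)c2ccccc2)[C@@H]1OC(C)=O | intermediate
8 | (3S,4R)-3-acetoxy-2-oxo-1-(triethylsilyloxy)hex-5-en-4-yl benzoate | C=C[C@@H](OC(=O)c1ccccc1)[C@H](OC(C)=O)C(=O)CO[Si](CC)(CC)CC | intermediate (not isolated)
9 | (3S,4R)-3-acetoxy-1-hydroxy-2-oxohex-5-en-4-yl benzoate | C=C[C@@H](OC(=O)c1ccccc1)[C@H](OC(C)=O)C(=O)CO | intermediate
10 | allyl alcohol | C=CCO | starting material
11 | allyl methoxymethyl ether | C=CCOCOC | intermediate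
12 | diisopropyl [(2Z)-3-(methoxymethoxy)prop-2-en-1-yl]boronate | COCO/C=C\CB(OC(C)C)OC(C)C | intermediate
13 | cyclic isopropyl borate (2-isopropoxy-1,3,2-dioxaborolane across the tertiary O and the CH2O) of (3S,4R,5S,6R)-5-acetoxy-6-benzoyloxy-4-(hydroxymethyl)-3-(methoxymethoxy)octa-1,7-dien-4-ol | C=C[C@@H](OC(=O)c1ccccc1)[C@H](OC(C)=O)[C@@]1(COB(OC(C)C)O1)[C@@H](OCOC)C=C | intermediate (not isolated)
14 | cyclic isopropyl borate (spiro 2-isopropoxy-1,3,2-dioxaborolane across O1 and O7) of 15 | CC(=O)O[C@H]1[C@H](OC(=O)c2ccccc2)C=C[C@H](OCOC)[C@]13COB(OC(C)C)O3 | intermediate (not isolated)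
15 | (1R,2S,3R,6S)-2-acetoxy-3-benzoyloxy-1-(hydroxymethyl)-6-(methoxymethoxy)cyclohex-4-en-1-ol | CC(=O)O[C@H]1[C@H](OC(=O)c2ccccc2)C=C[C@H](OCOC)[C@]1(O)CO | intermediate
16 | [(1R,2S,3R,6S)-2-acetoxy-3-benzoyloxy-1-hydroxy-6-(methoxymethoxy)cyclohex-4-en-1-yl]methyl benzoate | CC(=O)O[C@H]1[C@H](OC(=O)c2ccccc2)C=C[C@H](OCOC)[C@]1(O)COC(=O)c1ccccc1 | intermediate
17 | [(1R,2S,3R,6S)-2-acetoxy-3-benzoyloxy-1,6-dihydroxycyclohex-4-en-1-yl]methyl benzoate | CC(=O)O[C@H]1[C@H](OC(=O)c2ccccc2)C=C[C@H](O)[C@]1(O)COC(=O)c1ccccc1 | target

**Count and risks**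

Total step count: 11. Longest linear sequence: 9 steps (steps 1–6, then 9–11).

Steps most likely to fail:

Step 9. The allyl transfer may show poor facial selectivity at the ketone, or enol ether left over from 12 may deactivate the metathesis catalyst so that ring closure stalls. Fallback: set out from 9. Benzoylation of the primary hydroxyl (BzCl, pyridine) gives the triester ketone F1. Addition of the Et2Al derivative of lithiated 11 (s-BuLi, then Et2AlCl, THF, −78 °C), a reagent class that transfers the oxygen-bearing carbon of alkoxyallyl anions to ketones with syn selectivity, gives the diene alcohol F2, which is isolated and purified. A separate ring-closing metathesis of F2 with the second-generation Grubbs catalyst comes back to the route at 16.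

Step 6. The α-acetoxy group of the liberated ketone may be lost reductively while Zn is present, or base released in the ring opening may cause elimination or acyl migration. Fallback: set out from 6, isolated after the silylation stage of step 5. Bernet–Vasella fragmentation of this alcohol gives the α-hydroxy ketone F3, which carries no α-acyloxy group during the reduction. Acetylation (Ac2O, pyridine) then comes back to the route at 8.

Step 11. The O7 benzoate or the acetate may migrate toward the freed C6 hydroxyl, or a methylene acetal may close between O6 and O1 under the Lewis acid. Fallback: set out from 15 and cleave the methoxymethyl ether there (ZnBr2, n-PrSH) to give the triol F4, in which no ester sits 1,3 to the new hydroxyl. Primary-selective benzoylation with 1-(benzoyloxy)benzotriazole and Et3N then comes back to the route at 17.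

Further compounds
F1 | step 9 | (3S,4R)-3-acetoxy-2-oxohex-5-ene-1,4-diyl dibenzoate | C=C[C@@H](OC(=O)c1ccccc1)[C@H](OC(C)=O)C(=O)COC(=O)c1ccccc1
F2 | step 9 | (3S,4R,5S,6R)-5-acetoxy-4-(benzoyloxymethyl)-4-hydroxy-3-(methoxymethoxy)octa-1,7-dien-6-yl benzoate | C=C[C@@H](OC(=O)c1ccccc1)[C@H](OC(C)=O)[C@@](O)(COC(=O)c1ccccc1)[C@@H](OCOC)C=C
F3 | step 6 | (3S,4R)-3-hydroxy-2-oxo-1-(triethylsilyloxy)hex-5-en-4-yl benzoate | C=C[C@@H](OC(=O)c1ccccc1)[C@H](O)C(=O)CO[Si](CC)(CC)CC
F4 | step 11 | (1R,2S,3R,6S)-2-acetoxy-3-benzoyloxy-1-(hydroxymethyl)cyclohex-4-ene-1,6-diol | CC(=O)O[C@H]1[C@H](OC(=O)c2ccccc2)C=C[C@H](O)[C@]1(O)CO
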